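The route rests on disconnecting the carbocycle at C4a–C5 and C8–C8a. C5 and C8 both carry a heteroatom and sit at the two ends of the C4a=C8a bond that the pyranone ring shares with the carbocycle, so this bond can act as dienophile towards a 1,4-dioxygenated butadiene. One operation then closes the carbocycle, sets C5 and C8 cis and in the required absolute sense through a sulfinyl auxiliary on C4a, and expels that auxiliary to restore the pyranone. The precursor is the 2-(arylethyl)-4-pyranone bearing an (S)-p-tolylsulfinyl group at C5 of the pyranone (the later C4a); the diene carries one silyloxy and one acetoxy end, so that O5 and O8 emerge differently protected.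

Key step: step 10

Abbreviation: Ar = 4-methoxy-3-[(triisopropylsilyl)oxy]phenyl.
Remark on the chemistry: in step 8 the enantiomer of diethyl tartrate that leads to the (S)-sulfoxide is assigned by a test reaction; diacetate 13 is taken as purchasable.

Step 1
Reactants: 1 isovanillin
Product: 2 4-methoxy-3-[(triisopropylsilyl)oxy]benzaldehyde
Conditions: iPr3SiCl, imidazole, DMF, rt
Reagents that add atoms: chlorotriisopropylsilane, CC(C)[Si](Cl)(C(C)C)C(C)C
Why: Silyl ether formation at the phenol; the triisopropylsilyl group is chosen because, unlike a tert-butyldimethylsilyl aryl ether, it should survive the carbonate methanolysis of step 11 and the buffered fluoride of step 13.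

Step 2
Reactants: 3 kojic acid
Product: 4 chlorokojic acid (2-(chloromethyl)-5-hydroxy-4H-pyran-4-one)
Conditions: SOCl2 (neat), rt
Reagents that add atoms: thionyl chloride, O=S(Cl)Cl
Why: Deoxychlorination of the primary alcohol through its chlorosulfite, which should leave the enolic C5 hydroxyl untouched.

Step 3
Reactants: 4 chlorokojic acid
Product: 5 [(5-hydroxy-4-oxo-4H-pyran-2-yl)methyl]triphenylphosphonium chloride
Conditions: PPh3, MeCN, reflux
Reagents that add atoms: triphenylphosphine, c1ccc(cc1)P(c1ccccc1)c1ccccc1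
Why: SN2 quaternisation of triphenylphosphine by the activated primary chloride should give the Wittig salt.

Step 4
Reactants: 5 [(5-hydroxy-4-oxo-4H-pyran-2-yl)methyl]triphenylphosphonium chloride, 2 4-methoxy-3-[(triisopropylsilyl)oxy]benzaldehyde
Product: 7 5-hydroxy-2-(2-Ar-ethenyl)-4H-pyran-4-one (E/Z mixture), via phosphorus ylide 6 (not isolated)
Conditions: LiN(SiMe3)2 (2.1 equiv), THF, −78 °C to rt; aq. NH4Cl
Reagents that add atoms: none
Why: Wittig olefination, in which the first equivalent of base forms the enolate of the C5 hydroxyl and the second the pyranone-stabilised ylide that condenses with 2; the E/Z ratio does not matter because the alkene is hydrogenated next.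

Step 5
Reactants: 7 5-hydroxy-2-(2-Ar-ethenyl)-4H-pyran-4-one
Product: 8 5-hydroxy-2-(2-Ar-ethyl)-4H-pyran-4-one
Conditions: H2 (1 atm), Pd/C, EtOAc, rt
Reagents that add atoms: none
Why: Heterogeneous catalytic hydrogenation should saturate the styrene-type double bond, while the vinylogous-ester double bonds of the pyranone and the aryl silyl ether remain.

Step 6
Reactants: 8 5-hydroxy-2-(2-Ar-ethyl)-4H-pyran-4-one
Product: 9 6-(2-Ar-ethyl)-4-oxo-4H-pyran-3-yl trifluoromethanesulfonate
Conditions: Tf2O, pyridine, CH2Cl2, −20 to 0 °C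
Reagents that add atoms: trifluoromethanesulfonic anhydride, O=S(=O)(OS(=O)(=O)C(F)(F)F)C(F)(F)F
Why: O-Sulfonylation of the enolic hydroxyl turns C5 of the pyranone into a site for cross-coupling.

Step 7
Reactants: 9 6-(2-Ar-ethyl)-4-oxo-4H-pyran-3-yl trifluoromethanesulfonate, 10 4-methylbenzenethiol
Product: 11 2-(2-Ar-ethyl)-5-[(4-methylphenyl)sulfanyl]-4H-pyran-4-one
Conditions: Pd2(dba)3, Xantphos, iPr2NEt, 1,4-dioxane, 90 °C
Reagents that add atoms: none
Why: Palladium-catalysed C–S cross-coupling, in which zerovalent palladium with the wide-bite-angle ligand inserts into the C–OTf bond, the thiolate replaces triflate on the metal and reductive elimination forms the C5–S bond.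

Step 8
Reactants: 11 2-(2-Ar-ethyl)-5-[(4-methylphenyl)sulfanyl]-4H-pyran-4-one
Product: 12 2-(2-Ar-ethyl)-5-[(S)-4-methylbenzenesulfinyl]-4H-pyran-4-one
Conditions: Ti(OiPr)4 (0.3 equiv), diethyl tartrate (antipode giving the (S)-sulfoxide), H2O, iPr2NEt, cumene hydroperoxide, toluene, −20 °C; recrystallisation
Reagents that add atoms: cumene hydroperoxide, CC(C)(OO)c1ccccc1
Why: Titanium–tartrate-mediated asymmetric sulfoxidation (Kagan oxidation), in which the chiral titanium peroxo complex delivers oxygen to one of the two enantiotopic sulfur lone pairs and so sets the S configuration at sulfur, with recrystallisation to raise the enantiomeric purity.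

Step 9
Reactants: 13 (1E,3E)-buta-1,3-diene-1,4-diyl diacetate
Product: 15 (1E,3E)-4-[(tert-butyldimethylsilyl)oxy]buta-1,3-dien-1-yl acetate, via dienolate 14 (not isolated)
Conditions: MeLi (2.0 equiv), THF, −78 °C; then tBuMe2SiCl, DMPU, −78 to 0 °C
Reagents that add atoms: tert-butylchlorodimethylsilane, CC(C)(C)[Si](C)(C)Cl
Why: Cleavage of one enol acetate by methyllithium (the acetone formed consumes the second equivalent) should give the lithium dienolate with both E double bonds intact, its charge slowing cleavage of the second acetate, and O-silylation traps it.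

Step 10
Reactants: 12 2-(2-Ar-ethyl)-5-[(S)-4-methylbenzenesulfinyl]-4H-pyran-4-one, 15 (1E,3E)-4-[(tert-butyldimethylsilyl)oxy]buta-1,3-dien-1-yl acetate
Product: 17 (5R,8S)-5-[(tert-butyldimethylsilyl)oxy]-2-(2-Ar-ethyl)-4-oxo-5,8-dihydro-4H-chromen-8-yl acetate (5,8-cis, C6=C7 alkene), via sulfinyl cycloadduct 16 (not isolated)
Conditions: ZnBr2 (1.5 equiv), 15 (2 equiv), CH2Cl2, −20 °C to rt; pH 7 buffer
Reagents that add atoms: none
Why: Proposed new method: ZnBr2 bridges the sulfinyl oxygen and the C4 carbonyl of 12, which lowers the LUMO of the pyranone C5=C6 bond (the later C4a=C8a) and holds the p-tolyl group over one face; diene 15 then adds suprafacially in a concerted, asynchronous [4+2] cycloaddition that forms C8–C8a ahead of C4a–C5 and closes the six-membered carbocycle by intermolecular annulation across that bond, and adduct 16 loses p-toluenesulfenic acid by thermal syn-elimination of the C4a sulfoxide with the cis hydrogen on C8a, which restores the pyranone. The closest known reaction types are the tandem Diels–Alder/sulfoxide elimination of enantiopure 2-(p-tolylsulfinyl)-1,4-quinones and the Diels–Alder reaction of 3-acceptor-substituted chromones with oxygenated dienes; a monocyclic 4-pyranone has not been used in this way. C5 and C8 are set here: their cis relation by the E,E geometry of the diene, and their absolute configuration (5R,8S in 17) by the sulfur stereocentre, the diene adding to the lone-pair face of the chelate, anti to the p-tolyl group, in an endo transition state with the pyranone ring under the diene. Both facial and endo selectivity are needed, because an exo adduct formed on the same face would give the enantiomer of 17 once the sulfoxide is lost; the chelate and secondary overlap with the activated enone should secure them. Regioselectivity is needed as well and should follow from the polarisation of both partners: the acetoxy-bearing diene terminus, made nucleophilic by the stronger silyloxy donor at the far end, bonds to the electrophilic O-bearing β-carbon C6 (C8a), so that the silyl ether ends on C5 and the acetate on C8. This mixed diene is preferred to a diacyloxy diene because it is more electron-rich, leaves a poor leaving group on C5 (less aromatisation) and delivers O5 and O8 already differentiated.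

Step 11
Reactants: 17 (5R,8S)-5-[(tert-butyldimethylsilyl)oxy]-2-(2-Ar-ethyl)-4-oxo-5,8-dihydro-4H-chromen-8-yl acetate
Product: 18 (5R,8S)-5-[(tert-butyldimethylsilyl)oxy]-8-hydroxy-2-(2-Ar-ethyl)-5,8-dihydro-4H-chromen-4-one
Conditions: K2CO3 (0.2 equiv), MeOH, 0 °C
Reagents that add atoms: none
Why: Carbonate-catalysed transesterification should remove only the C8 acetate, since both silyl ethers are stable to it and the poor silyloxy leaving group at C5 holds back base-induced aromatisation; no stereocentre is touched.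

Step 12
Reactants: 18 (5R,8S)-5-[(tert-butyldimethylsilyl)oxy]-8-hydroxy-2-(2-Ar-ethyl)-5,8-dihydro-4H-chromen-4-one
Product: 19 (5R,8R)-5-[(tert-butyldimethylsilyl)oxy]-8-chloro-2-(2-Ar-ethyl)-5,8-dihydro-4H-chromen-4-one (5,8-trans)
Conditions: PPh3, hexachloroacetone, CH2Cl2, −20 to 0 °C
Reagents that add atoms: hexachloroacetone, O=C(C(Cl)(Cl)Cl)C(Cl)(Cl)Cl
Why: Appel-type deoxychlorination, in which chloride displaces the C8 alkoxyphosphonium group in an SN2 step that inverts C8 and places chlorine trans to the C5 oxygen, direct substitution being favoured over ionisation because C8 is attached to the electron-poor C8a.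

Step 13
Reactants: 19 (5R,8R)-5-[(tert-butyldimethylsilyl)oxy]-8-chloro-2-(2-Ar-ethyl)-5,8-dihydro-4H-chromen-4-one
Product: 20 (5R,8R)-8-chloro-5-hydroxy-2-(2-Ar-ethyl)-5,8-dihydro-4H-chromen-4-one
Conditions: HF·pyridine, pyridine, THF, 0 °C
Reagents that add atoms: none
Why: Fluoride-mediated desilylation under buffered, weakly acidic conditions should cleave the alkyl silyl ether much faster than the aryl triisopropylsilyl ether and, being free of base, leave the allylic chloride and both stereocentres intact.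

Step 14
Reactants: 20 (5R,8R)-8-chloro-5-hydroxy-2-(2-Ar-ethyl)-5,8-dihydro-4H-chromen-4-one
Product: 22 (5S,6S,7S,8R)-8-chloro-5,6,7-trihydroxy-2-(2-Ar-ethyl)-5,6,7,8-tetrahydro-4H-chromen-4-one, via osmate ester 21 (not isolated)
Conditions: OsO4 (1.1 equiv), TMEDA, CH2Cl2, −78 °C; then HCl, MeOH, rt
Reagents that add atoms: osmium tetroxide, O=[Os](=O)(=O)=O
Why: Hydroxyl-directed syn-dihydroxylation, a [3+2] addition of OsO4·TMEDA hydrogen-bonded to the C5 hydroxyl, should form both new C–O bonds on the face of C6=C7 syn to that hydroxyl and anti to the C8 chlorine (setting C6 and C7), and acidic methanol then frees the diol without the base that would close the chlorohydrin to an epoxide.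

Step 15
Reactants: 22 (5S,6S,7S,8R)-8-chloro-5,6,7-trihydroxy-2-(2-Ar-ethyl)-5,6,7,8-tetrahydro-4H-chromen-4-one
Product: 23 (5S,6S,7S,8R)-8-chloro-5,6,7-trihydroxy-2-[2-(3-hydroxy-4-methoxyphenyl)ethyl]-5,6,7,8-tetrahydro-4H-chromen-4-one
Conditions: Bu4NF, AcOH, THF, 0 °C
Reagents that add atoms: none
Why: Fluoride cleavage of the aryl silyl ether, buffered with acetic acid so that the trans-chlorohydrin is not exposed to base, should release the target.

Compound list
1 | isovanillin (3-hydroxy-4-methoxybenzaldehyde) | COc1ccc(C=O)cc1O | starting material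
2 | 4-methoxy-3-[(triisopropylsilyl)oxy]benzaldehyde | COc1ccc(C=O)cc1O[Si](C(C)C)(C(C)C)C(C)C | intermediate
3 | kojic acid (5-hydroxy-2-(hydroxymethyl)-4H-pyran-4-one) | OCc1cc(=O)c(O)co1 | starting material
4 | chlorokojic acid (2-(chloromethyl)-5-hydroxy-4H-pyran-4-one) | ClCc1cc(=O)c(O)co1 | intermediate
5 | [(5-hydroxy-4-oxo-4H-pyran-2-yl)methyl]triphenylphosphonium chloride | [Cl-].O=c1cc(C[P+](c2ccccc2)(c2ccccc2)c2ccccc2)occ1O | intermediate
6 | lithium 4-oxo-6-[(triphenylphosphoranylidene)methyl]-4H-pyran-3-olate (ylide, not isolated) | [Li+].[O-]c1coc(C=P(c2ccccc2)(c2ccccc2)c2ccccc2)cc1=O | intermediate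
7 | 5-hydroxy-2-(2-Ar-ethenyl)-4H-pyran-4-one, E/Z mixture | COc1ccc(C=Cc2cc(=O)c(O)co2)cc1O[Si](C(C)C)(C(C)C)C(C)C | intermediate
8 | 5-hydroxy-2-(2-Ar-ethyl)-4H-pyran-4-one | COc1ccc(CCc2cc(=O)c(O)co2)cc1O[Si](C(C)C)(C(C)C)C(C)C | intermediate
9 | 6-(2-Ar-ethyl)-4-oxo-4H-pyran-3-yl trifluoromethanesulfonate | COc1ccc(CCc2cc(=O)c(OS(=O)(=O)C(F)(F)F)co2)cc1O[Si](C(C)C)(C(C)C)C(C)C | intermediate
10 | 4-methylbenzenethiol | Cc1ccc(S)cc1 | starting material
11 | 2-(2-Ar-ethyl)-5-[(4-methylphenyl)sulfanyl]-4H-pyran-4-one | COc1ccc(CCc2cc(=O)c(Sc3ccc(C)cc3)co2)cc1O[Si](C(C)C)(C(C)C)C(C)C | intermediate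
12 | 2-(2-Ar-ethyl)-5-[(S)-4-methylbenzenesulfinyl]-4H-pyran-4-one | COc1ccc(CCc2cc(=O)c([S@@](=O)c3ccc(C)cc3)co2)cc1O[Si](C(C)C)(C(C)C)C(C)C | intermediate
13 | (1E,3E)-buta-1,3-diene-1,4-diyl diacetate | CC(=O)O/C=C/C=C/OC(C)=O | starting material
14 | lithium (1E,3E)-4-acetoxybuta-1,3-dien-1-olate (not isolated) | [Li+].[O-]/C=C/C=C/OC(C)=O | intermediate
15 | (1E,3E)-4-[(tert-butyldimethylsilyl)oxy]buta-1,3-dien-1-yl acetate | CC(=O)O/C=C/C=C/O[Si](C)(C)C(C)(C)C | intermediate
16 | (4aR,5R,8S,8aS)-5-[(tert-butyldimethylsilyl)oxy]-2-(2-Ar-ethyl)-4a-[(S)-4-methylbenzenesulfinyl]-4-oxo-4a,5,8,8a-tetrahydro-4H-chromen-8-yl acetate (endo cycloadduct, not isolated) | COc1ccc(CCC2=CC(=O)[C@]3([S@@](=O)c4ccc(C)cc4)[C@H](O[Si](C)(C)C(C)(C)C)C=C[C@H](OC(C)=O)[C@@H]3O2)cc1O[Si](C(C)C)(C(C)C)C(C)C | intermediate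
17 | (5R,8S)-5-[(tert-butyldimethylsilyl)oxy]-2-(2-Ar-ethyl)-4-oxo-5,8-dihydro-4H-chromen-8-yl acetate (cis) | COc1ccc(CCc2cc(=O)c3c(o2)[C@@H](OC(C)=O)C=C[C@H]3O[Si](C)(C)C(C)(C)C)cc1O[Si](C(C)C)(C(C)C)C(C)C | intermediate
18 | (5R,8S)-5-[(tert-butyldimethylsilyl)oxy]-8-hydroxy-2-(2-Ar-ethyl)-5,8-dihydro-4H-chromen-4-one | COc1ccc(CCc2cc(=O)c3c(o2)[C@@H](O)C=C[C@H]3O[Si](C)(C)C(C)(C)C)cc1O[Si](C(C)C)(C(C)C)C(C)C | intermediate
19 | (5R,8R)-5-[(tert-butyldimethylsilyl)oxy]-8-chloro-2-(2-Ar-ethyl)-5,8-dihydro-4H-chromen-4-one (trans) | COc1ccc(CCc2cc(=O)c3c(o2)[C@H](Cl)C=C[C@H]3O[Si](C)(C)C(C)(C)C)cc1O[Si](C(C)C)(C(C)C)C(C)C | intermediate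
20 | (5R,8R)-8-chloro-5-hydroxy-2-(2-Ar-ethyl)-5,8-dihydro-4H-chromen-4-one | COc1ccc(CCc2cc(=O)c3c(o2)[C@H](Cl)C=C[C@H]3O)cc1O[Si](C(C)C)(C(C)C)C(C)C | intermediate
21 | cyclic 6,7-osmate ester of 22 (hexavalent osmium, dioxo, TMEDA chelate; not isolated) | COc1ccc(CCc2cc(=O)c3c(o2)[C@H](Cl)[C@H]4O[Os](=O)(=O)O[C@H]4[C@H]3O)cc1O[Si](C(C)C)(C(C)C)C(C)C.CN(C)CCN(C)C | intermediate
22 | (5S,6S,7S,8R)-8-chloro-5,6,7-trihydroxy-2-(2-Ar-ethyl)-5,6,7,8-tetrahydro-4H-chromen-4-one | COc1ccc(CCc2cc(=O)c3c(o2)[C@H](Cl)[C@@H](O)[C@@H](O)[C@H]3O)cc1O[Si](C(C)C)(C(C)C)C(C)C | intermediate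
23 | (5S,6S,7S,8R)-8-chloro-5,6,7-trihydroxy-2-[2-(3-hydroxy-4-methoxyphenyl)ethyl]-5,6,7,8-tetrahydro-4H-chromen-4-one | COc1ccc(CCc2cc(=O)c3c(o2)[C@H](Cl)[C@@H](O)[C@@H](O)[C@H]3O)cc1O | target

Total step count: 15. Longest linear sequence: 13 steps (3 → 4 → 5 → 7 → 8 → 9 → 11 → 12 → 17 → 18 → 19 → 20 → 22 → 23).

Steps most likely to fail

1. Step 10 (proposed new method).
- What may go wrong: the cycloaddition may be too slow, because the vinylogous-ester stabilisation of the pyranone is only partly offset by the sulfinyl group and zinc.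
- Facial, endo/exo or regiochemical control may be incomplete, and the first two translate directly into loss of enantiomeric purity.
- Sulfenic acid may be lost towards C5, whose hydrogen is also cis to sulfur in the endo adduct, instead of towards C8a.
- The 1,4-dioxygenated cyclohexadiene may aromatise by 1,4-elimination.

Fallback (known reaction types only, ring closed by metathesis, both carbinol centres set by reagent control), setting out from 8 and coming back at 17. Hydroxymethylation at C6 of the pyranone with aqueous formaldehyde and NaOH would give the 5-hydroxy-6-(hydroxymethyl)pyranone F1. MnO2 would oxidise this to the 6-formyl-5-hydroxypyranone F2, and Tf2O with pyridine would give the formyl triflate F3. Catalytic enantioselective vinyl transfer from Zn(CH=CH2)2, with the enantiomer of a chiral amino alcohol ligand that delivers the S carbinol, would give the allylic alcohol F4. A carbonylative Stille coupling (CO, Bu3SnCH=CH2, Pd(PPh3)4, LiCl) would replace the triflate by an acryloyl group and give the vinyl ketone F5. Acetylation (Ac2O, pyridine) would give the allylic acetate F6. Corey–Bakshi–Shibata reduction with the (S)-methyl oxazaborolidine and BH3·SMe2, the hetaryl group acting as the large substituent, would set the R carbinol of the bis-allylic alcohol F7. Silylation with tBuMe2SiOTf and 2,6-lutidine would give the silyl ether diene F8. Ring-closing metathesis with the second-generation Grubbs catalyst would then form C6=C7 and give 17.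

2. Step 8.
- What may go wrong: oxygen transfer may discriminate poorly between the two sulfur lone pairs, because both sulfur substituents are flat sp2 groups of similar size.
- Over-oxidation to the sulfone may compete.

Fallback (sulfur stereocentre brought in ready-made, Andersen synthesis), setting out from 9 and coming back at 12. Stannylation with Me3SnSnMe3, Pd(PPh3)4 and LiCl in dioxane would give the 5-(trimethylstannyl)pyranone F9. Iodine would convert this into the 5-iodopyranone F10. Iodine–magnesium exchange with iPrMgCl·LiCl at −40 °C would give the pyranonylmagnesium chloride F11. Treated in the same flask with (1R,2S,5R)-menthyl (S)-p-toluenesulfinate, this would undergo substitution at sulfur with inversion and give 12 in the S configuration.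

3. Step 12.
- What may go wrong: the activated C8 oxygen may leave with allylic transposition (attack at C6), by ionisation with loss of configuration, or by 1,4-elimination to the aromatic chromone, instead of by clean SN2 displacement.

Fallback (chlorine introduced by epoxide opening, not by displacement of an activated alcohol), setting out from 17 and coming back at 22. PdCl2(MeCN)2 (divalent palladium) in THF would shift the allylic acetate suprafacially from C8 to C6 and give the 6-acetoxy-5,6-dihydrochromone F12, whose C7=C8 bond is conjugated with the pyranone. Methanolysis (K2CO3, MeOH, 0 °C) would give the allylic alcohol F13. Hydroxyl-directed epoxidation (VO(acac)2, tBuOOH) would give the syn 7,8-epoxy alcohol F14. HCl in ether at low temperature would open the epoxide at C8 with inversion to give the 5-O-silyl chlorohydrin F15. HF·pyridine would then remove the C5 silyl ether and give 22.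

Further compounds
F1 | step 10 | 5-hydroxy-6-(hydroxymethyl)-2-(2-Ar-ethyl)-4H-pyran-4-one | COc1ccc(CCc2cc(=O)c(O)c(CO)o2)cc1O[Si](C(C)C)(C(C)C)C(C)C
F2 | step 10 | 3-hydroxy-6-(2-Ar-ethyl)-4-oxo-4H-pyran-2-carbaldehyde | COc1ccc(CCc2cc(=O)c(O)c(C=O)o2)cc1O[Si](C(C)C)(C(C)C)C(C)C
F3 | step 10 | 2-formyl-6-(2-Ar-ethyl)-4-oxo-4H-pyran-3-yl trifluoromethanesulfonate | COc1ccc(CCc2cc(=O)c(OS(=O)(=O)C(F)(F)F)c(C=O)o2)cc1O[Si](C(C)C)(C(C)C)C(C)C
F4 | step 10 | 2-[(1S)-1-hydroxyprop-2-en-1-yl]-6-(2-Ar-ethyl)-4-oxo-4H-pyran-3-yl trifluoromethanesulfonate | COc1ccc(CCc2cc(=O)c(OS(=O)(=O)C(F)(F)F)c(o2)[C@@H](O)C=C)cc1O[Si](C(C)C)(C(C)C)C(C)C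
F5 | step 10 | 2-[(1S)-1-hydroxyprop-2-en-1-yl]-6-(2-Ar-ethyl)-3-(prop-2-enoyl)-4H-pyran-4-one | COc1ccc(CCc2cc(=O)c(C(=O)C=C)c(o2)[C@@H](O)C=C)cc1O[Si](C(C)C)(C(C)C)C(C)C
F6 | step 10 | (1S)-1-[6-(2-Ar-ethyl)-4-oxo-3-(prop-2-enoyl)-4H-pyran-2-yl]prop-2-en-1-yl acetate | COc1ccc(CCc2cc(=O)c(C(=O)C=C)c(o2)[C@@H](OC(C)=O)C=C)cc1O[Si](C(C)C)(C(C)C)C(C)C
F7 | step 10 | (1S)-1-{3-[(1R)-1-hydroxyprop-2-en-1-yl]-6-(2-Ar-ethyl)-4-oxo-4H-pyran-2-yl}prop-2-en-1-yl acetate | COc1ccc(CCc2cc(=O)c([C@H](O)C=C)c(o2)[C@@H](OC(C)=O)C=C)cc1O[Si](C(C)C)(C(C)C)C(C)C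
F8 | step 10 | (1S)-1-{3-[(1R)-1-[(tert-butyldimethylsilyl)oxy]prop-2-en-1-yl]-6-(2-Ar-ethyl)-4-oxo-4H-pyran-2-yl}prop-2-en-1-yl acetate | COc1ccc(CCc2cc(=O)c([C@H](O[Si](C)(C)C(C)(C)C)C=C)c(o2)[C@@H](OC(C)=O)C=C)cc1O[Si](C(C)C)(C(C)C)C(C)C
F9 | step 8 | 2-(2-Ar-ethyl)-5-(trimethylstannyl)-4H-pyran-4-one | COc1ccc(CCc2cc(=O)c([Sn](C)(C)C)co2)cc1O[Si](C(C)C)(C(C)C)C(C)C
F10 | step 8 | 5-iodo-2-(2-Ar-ethyl)-4H-pyran-4-one | COc1ccc(CCc2cc(=O)c(I)co2)cc1O[Si](C(C)C)(C(C)C)C(C)C
F11 | step 8 | [6-(2-Ar-ethyl)-4-oxo-4H-pyran-3-yl]magnesium chloride (not isolated) | COc1ccc(CCc2cc(=O)c([Mg]Cl)co2)cc1O[Si](C(C)C)(C(C)C)C(C)C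
F12 | step 12 | (5S,6R)-5-[(tert-butyldimethylsilyl)oxy]-2-(2-Ar-ethyl)-4-oxo-5,6-dihydro-4H-chromen-6-yl acetate | COc1ccc(CCc2cc(=O)c3c(o2)C=C[C@@H](OC(C)=O)[C@H]3O[Si](C)(C)C(C)(C)C)cc1O[Si](C(C)C)(C(C)C)C(C)C
F13 | step 12 | (5S,6R)-5-[(tert-butyldimethylsilyl)oxy]-6-hydroxy-2-(2-Ar-ethyl)-5,6-dihydro-4H-chromen-4-one | COc1ccc(CCc2cc(=O)c3c(o2)C=C[C@@H](O)[C@H]3O[Si](C)(C)C(C)(C)C)cc1O[Si](C(C)C)(C(C)C)C(C)C
F14 | step 12 | 7,8-epoxy-6-hydroxy-5-[(tert-butyldimethylsilyl)oxy]-2-(2-Ar-ethyl)-5,6,7,8-tetrahydro-4H-chromen-4-one, all three oxygens on the same face | COc1ccc(CCc2cc(=O)c3c(o2)[C@@H]4[C@@H](O4)[C@@H](O)[C@H]3O[Si](C)(C)C(C)(C)C)cc1O[Si](C(C)C)(C(C)C)C(C)C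
F15 | step 12 | 5-O-(tert-butyldimethylsilyl) ether of 22 | COc1ccc(CCc2cc(=O)c3c(o2)[C@H](Cl)[C@@H](O)[C@@H](O)[C@H]3O[Si](C)(C)C(C)(C)C)cc1O[Si](C(C)C)(C(C)C)C(C)C
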